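The peroxide bridge is cut at the C5–O bond only. C5 is a tertiary allylic carbon of the cyclohexene ring (C3=C4–C5) and sits 1,4 across that ring from C2, which carries the first oxygen pair as a hydroperoxide on the convex face. Mild acid ionises the C5 carbinol to a C3–C5 allyl cation and the C2 hydroperoxide traps it transannularly, closing the 2,3-dioxabicyclo[2.2.2]octene and setting C5 in one operation, without ever forming the ring-opening-prone bicyclo[4.2.0]octa-2,4-diene. The substrate is the fully assembled pyrone-bearing bicyclo[4.2.0]oct-3-ene carrying the C2 hydroperoxide and the C5 tertiary alcohol, made by Birch alkylation, epoxynitrile cyclobutane closure and a Schenck ene reaction.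

Key step: step 17

Remark: carbocycle locants follow bicyclo[4.2.0]octane (C1 and C6 fusion carbons, C7 pyrone-bearing, C8 CHMe), also for open-chain precursors; it is assumed that (S)-DTBM-SEGPHOS delivers hydride to the Re face in step 4, otherwise its antipode is used.

Step 1
Reactants: 1 3,5-dimethylbenzoic acid
Product: 3 1,3,5-trimethylcyclohexa-2,5-diene-1-carboxylic acid, via dilithium dienediolate 2 (not isolated)
Conditions: Li, NH3 (l), THF, −78 °C; MeI, −78 °C to rt; aq. NH4Cl, then cold HCl to pH 3
Reagents that add atoms: iodomethane (CI)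
Why: Birch reduction of the benzoate gives the 1,4-dihydro dienediolate, and its alkylation at the ipso carbon (Birch reductive alkylation) builds the quaternary C1 flanked by two enantiotopic trisubstituted alkenes; no stereocentre is formed.

Step 2
Reactants: 3 1,3,5-trimethylcyclohexa-2,5-diene-1-carboxylic acid
Product: 4 1-(1,3,5-trimethylcyclohexa-2,5-dien-1-yl)ethan-1-one
Conditions: MeLi (2.5 equiv), Et2O, 0 °C to rt; cold aq. NH4Cl
Reagents that add atoms: methyllithium ([Li]C)
Why: Addition of methyllithium to the lithium carboxylate stops at the gem-diolate, which collapses to the methyl ketone on work-up (organolithium ketone synthesis from a carboxylic acid); the α-quaternary centre suppresses over-addition.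

Step 3
Reactants: 4 1-(1,3,5-trimethylcyclohexa-2,5-dien-1-yl)ethan-1-one; 5 triethyl phosphonoacetate
Product: 7 ethyl (2E)-3-(1,3,5-trimethylcyclohexa-2,5-dien-1-yl)but-2-enoate, via sodium phosphonate carbanion 6 (not isolated)
Conditions: NaH, DME, 0 °C; then 4, 85 °C
Reagents that add atoms: none
Why: Horner–Wadsworth–Emmons olefination of the hindered methyl ketone should place the ester trans to the bulky dienyl group (E), which step 4 needs for a single sense of induction.

Step 4
Reactants: 7 ethyl (2E)-3-(1,3,5-trimethylcyclohexa-2,5-dien-1-yl)but-2-enoate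
Product: 8 ethyl (3S)-3-(1,3,5-trimethylcyclohexa-2,5-dien-1-yl)butanoate
Conditions: Cu(OAc)2 (cat.), (S)-DTBM-SEGPHOS, (MeO)2MeSiH, t-BuOH, toluene, 0 °C to rt
Reagents that add atoms: none
Why: Copper hydride-catalysed asymmetric conjugate reduction of the β,β-disubstituted enoate delivers hydride to the Re face of the β-carbon under ligand control and sets the future C8 as S; the isolated ring alkenes are not reduced.

Step 5
Reactants: 8 ethyl (3S)-3-(1,3,5-trimethylcyclohexa-2,5-dien-1-yl)butanoate
Product: 9 (3S)-3-(1,3,5-trimethylcyclohexa-2,5-dien-1-yl)butanenitrile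
Conditions: Me3Al, NH3 (gives Me2AlNH2), xylene, 125 °C
Reagents that add atoms: dimethylaluminium amide (C[Al](C)N)
Why: Aminolysis of the ester by the aluminium amide and dehydration of the amide in the same flask (aluminium amide ester-to-nitrile conversion) gives the nitrile without touching the C3 stereocentre.

Step 6
Reactants: 9 (3S)-3-(1,3,5-trimethylcyclohexa-2,5-dien-1-yl)butanenitrile
Product: 11 (3S)-2-methyl-3-(1,3,5-trimethylcyclohexa-2,5-dien-1-yl)butanenitrile (both C2 epimers), via lithiated nitrile 10 (not isolated)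
Conditions: LDA, THF, −78 °C; MeI, −78 °C
Reagents that add atoms: iodomethane (CI)
Why: Deprotonation α to the nitrile and SN2 methylation (nitrile α-alkylation) installs the future C7 methyl; the new centre forms as a mixture, which does not matter because step 8 planarises it again.

Step 7
Reactants: 11 (3S)-2-methyl-3-(1,3,5-trimethylcyclohexa-2,5-dien-1-yl)butanenitrile
Product: 12 (3S)-3-[2,3:5,6-diepoxy-1,3,5-trimethylcyclohexyl]-2-methylbutanenitrile (oxiranes cis to the C1 methyl; both C2 epimers)
Conditions: mCPBA (2.3 equiv), NaHCO3, CH2Cl2, 0 °C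
Reagents that add atoms: 3-chloroperoxybenzoic acid (OOC(=O)c1cccc(Cl)c1)
Why: Prilezhaev epoxidation of both trisubstituted ring alkenes should occur from the face of the small C1 methyl group, away from the branched side chain, so that both oxiranes lie anti to the chain as the closure in step 8 requires.

Step 8
Reactants: 12 (3S)-3-[2,3:5,6-diepoxy-1,3,5-trimethylcyclohexyl]-2-methylbutanenitrile
Product: 14 (1R,2S,3R,5S,6S,7S,8S)-2,3-epoxy-1,3,5,7,8-pentamethyl-5-(triethylsilyloxy)bicyclo[4.2.0]octane-7-carbonitrile, via potassium alkoxide 13 (not isolated)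
Conditions: KHMDS, toluene, 0 °C to rt; then TESOTf, −78 to 0 °C
Reagents that add atoms: triethylsilyl trifluoromethanesulfonate (CC[Si](CC)(CC)OS(=O)(=O)C(F)(F)F)
Why: Stork epoxynitrile cyclisation: the planar nitrile-stabilised carbanion (both C7 epimers converge) opens an oxirane at its secondary carbon from the face opposite to oxygen in a 4-exo-tet closure that should prefer, of the two diastereotopic oxiranes, the one that leaves the C8 methyl on the convex face beside the C1 methyl, while the slim cyano group takes the concave position next to C5, so that C1, C6 and C7 are set together with the C5 carbinol (oxygen trans to C7); the tertiary alkoxide is silylated in the flask.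

Step 9
Reactants: 14 (1R,2S,3R,5S,6S,7S,8S)-2,3-epoxy-1,3,5,7,8-pentamethyl-5-(triethylsilyloxy)bicyclo[4.2.0]octane-7-carbonitrile
Product: 15 (1R,5S,6R,7S,8R)-1,3,5,7,8-pentamethyl-5-(triethylsilyloxy)bicyclo[4.2.0]oct-2-ene-7-carbonitrile
Conditions: WCl6, n-BuLi (2 equiv per W), THF, −78 °C to rt; then 14, rt
Reagents that add atoms: none
Why: Low-valent tungsten removes the oxirane oxygen (tungsten-mediated epoxide deoxygenation) and regenerates the C2=C3 alkene; nitrile and silyl ether are inert.

Step 10
Reactants: 15 (1R,5S,6R,7S,8R)-1,3,5,7,8-pentamethyl-5-(triethylsilyloxy)bicyclo[4.2.0]oct-2-ene-7-carbonitrile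
Product: 16 (1R,5S,6R,7S,8R)-1,3,5,7,8-pentamethyl-5-(triethylsilyloxy)bicyclo[4.2.0]oct-2-ene-7-carbaldehyde
Conditions: DIBAL, toluene, −78 °C; aq. tartaric acid work-up
Reagents that add atoms: water (O)
Why: Half-reduction of the nitrile by DIBAL to the aluminium imine and hydrolysis on work-up (nitrile-to-aldehyde reduction); the α-carbon is quaternary, so it cannot epimerise.

Step 11
Reactants: 16 (1R,5S,6R,7S,8R)-1,3,5,7,8-pentamethyl-5-(triethylsilyloxy)bicyclo[4.2.0]oct-2-ene-7-carbaldehyde; 17 methyl 2-methyl-3-oxopentanoate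
Product: 19 methyl 5-hydroxy-2,4-dimethyl-3-oxo-5-[(1R,5S,6R,7S,8R)-1,3,5,7,8-pentamethyl-5-(triethylsilyloxy)bicyclo[4.2.0]oct-2-en-7-yl]pentanoate (mixture at the three chain centres), via keto ester dianion 18 (not isolated)
Conditions: 17, LDA (2 equiv), THF, −78 to 0 °C; then 16, −78 °C; AcOH quench
Reagents that add atoms: none
Why: Aldol addition of the γ-carbon of the β-keto ester dianion to the non-enolisable neopentyl aldehyde; the three new chain centres form as a mixture and are removed in steps 12 and 13.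

Step 12
Reactants: 19 methyl 5-hydroxy-2,4-dimethyl-3-oxo-5-[bicyclic]pentanoate
Product: 20 methyl 2,4-dimethyl-3,5-dioxo-5-[(1R,5S,6R,7S,8R)-1,3,5,7,8-pentamethyl-5-(triethylsilyloxy)bicyclo[4.2.0]oct-2-en-7-yl]pentanoate
Conditions: Dess–Martin periodinane, NaHCO3, CH2Cl2, 0 °C to rt
Reagents that add atoms: none
Why: Dess–Martin oxidation of the secondary alcohol gives the 3,5-diketo ester; alkene and silyl ether are untouched.

Step 13
Reactants: 20 methyl 2,4-dimethyl-3,5-dioxo-5-[bicyclic]pentanoate
Product: 21 4-hydroxy-3,5-dimethyl-6-[(1R,5S,6R,7S,8R)-1,3,5,7,8-pentamethyl-5-(triethylsilyloxy)bicyclo[4.2.0]oct-2-en-7-yl]-2H-pyran-2-one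
Conditions: DBU, toluene, 80 °C
Reagents that add atoms: none
Why: Base-mediated enolisation and lactonisation of the δ-keto enol onto the methyl ester (pyranone cyclocondensation) gives the 4-hydroxy-2-pyranone with loss of methanol.

Step 14
Reactants: 21 4-hydroxy-3,5-dimethyl-6-[bicyclic]-2H-pyran-2-one
Product: 22 2-methoxy-3,5-dimethyl-6-[(1R,5S,6R,7S,8R)-1,3,5,7,8-pentamethyl-5-(triethylsilyloxy)bicyclo[4.2.0]oct-2-en-7-yl]-4H-pyran-4-one
Conditions: MeOTf, CH2Cl2, 0 °C to rt; aq. NaHCO3
Reagents that add atoms: methyl trifluoromethanesulfonate (COS(=O)(=O)C(F)(F)F)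
Why: The hard methylating agent alkylates the neutral hydroxypyranone at the lactone carbonyl oxygen and deprotonation on work-up gives the 2-methoxy-4-pyranone (regioselective pyranone O-methylation).

Step 15
Reactants: 22 2-methoxy-3,5-dimethyl-6-[5-(triethylsilyloxy) bicyclic]-4H-pyran-4-one
Product: 23 6-[(1R,5S,6R,7S,8R)-5-hydroxy-1,3,5,7,8-pentamethylbicyclo[4.2.0]oct-2-en-7-yl]-2-methoxy-3,5-dimethyl-4H-pyran-4-one
Conditions: TBAF, THF, rt to 40 °C
Reagents that add atoms: none
Why: Fluoride-induced desilylation frees the tertiary C5 alcohol; the pyrone and the alkene are stable to fluoride.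

Step 16
Reactants: 23 6-[(1R,5S,6R,7S,8R)-5-hydroxy-1,3,5,7,8-pentamethylbicyclo[4.2.0]oct-2-en-7-yl]-2-methoxy-3,5-dimethyl-4H-pyran-4-one
Product: 24 6-[(1R,2R,5S,6R,7S,8R)-2-hydroperoxy-5-hydroxy-1,3,5,7,8-pentamethylbicyclo[4.2.0]oct-3-en-7-yl]-2-methoxy-3,5-dimethyl-4H-pyran-4-one
Conditions: O2, tetraphenylporphyrin (cat.), visible light, CH2Cl2, −20 °C
Reagents that add atoms: dioxygen (O=O)
Why: Schenck ene reaction: singlet oxygen adds to C2 on the convex face, opposite to the cyclobutane and the pyrone that cover the other face, and takes a hydrogen suprafacially from C4 so that the alkene moves to C3=C4 and C2 is set R; bonding at C3 is impossible because C1 bears no hydrogen, and hydrogen bonding of the developing perepoxide to the cis C5 hydroxyl is counted on to favour abstraction at C4 over the C3 methyl group.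

Step 17
Reactants: 24 6-[(1R,2R,5S,6R,7S,8R)-2-hydroperoxy-5-hydroxy-1,3,5,7,8-pentamethylbicyclo[4.2.0]oct-3-en-7-yl]-2-methoxy-3,5-dimethyl-4H-pyran-4-one
Product: 25 6-[(1R,2R,5S,6R,7S,8R)-2,5-epidioxy-1,3,5,7,8-pentamethylbicyclo[4.2.0]oct-3-en-7-yl]-2-methoxy-3,5-dimethyl-4H-pyran-4-one
Conditions: PPTS (0.2 equiv), 4 Å molecular sieves, CH2Cl2–(CF3)2CHOH 4:1 (0.005 M), −20 to 0 °C
Reagents that add atoms: none
Why: The weak acid in an ionising, poorly nucleophilic medium promotes loss of water from the tertiary allylic C5 carbinol to the C3–C4–C5 allyl cation, and the terminal oxygen of the C2 hydroperoxide, held on the convex face, adds to C5 to form the C5–O bond (intramolecular SN1 peroxide formation). The closest known reaction type is the acid-catalysed displacement of tertiary or allylic alcohols by hydroperoxides, including the closure of 1,2-dioxanes from hydroperoxy tertiary alcohols, together with the silver-assisted closure of bicyclic peroxides from hydroperoxy halides. One ring is closed by the single new bond: seen through C1 and C6 it is a 6-exo closure of a 1,2-dioxane onto the cation terminus, seen through C3=C4 it is the endo closure of a 3,6-dihydro-1,2-dioxine, and it requires the carbocycle in a boat with C2 and C5 at bow and stern. The only new stereocentre, C5 (S), is dictated by C2 (R), because the peroxy oxygen can reach C5 only from the face on which it is tethered; either C5 epimer of the substrate or the allyl-transposed alcohol would therefore converge on the same product. The step needs attack at C5 instead of C3 and closure faster than proton loss, external capture or Hock cleavage: attack at C3 would give a strained 1,2-dioxetane, the 1,4 transannular geometry makes closure at C5 easy, and the weak acid, low temperature, high dilution and sieves hold back the side paths.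

Compound list
1 | 3,5-dimethylbenzoic acid | Cc1cc(C)cc(C(=O)O)c1 | starting material
2 | dilithium (3,5-dimethylcyclohexa-2,5-dien-1-ylidene)methanediolate | [Li+].[Li+].CC1=CC(=C([O-])[O-])C=C(C)C1 | intermediate
3 | 1,3,5-trimethylcyclohexa-2,5-diene-1-carboxylic acid | CC1=CC(C)(C(=O)O)C=C(C)C1 | intermediate
4 | 1-(1,3,5-trimethylcyclohexa-2,5-dien-1-yl)ethan-1-one | CC(=O)C1(C)C=C(C)CC(C)=C1 | intermediate
5 | triethyl phosphonoacetate | CCOC(=O)CP(=O)(OCC)OCC | starting material
6 | sodium salt of the carbanion of triethyl phosphonoacetate | [Na+].CCOC(=O)[CH-]P(=O)(OCC)OCC | intermediate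
7 | ethyl (2E)-3-(1,3,5-trimethylcyclohexa-2,5-dien-1-yl)but-2-enoate | CCOC(=O)/C=C(\C)C1(C)C=C(C)CC(C)=C1 | intermediate
8 | ethyl (3S)-3-(1,3,5-trimethylcyclohexa-2,5-dien-1-yl)butanoate | CCOC(=O)C[C@H](C)C1(C)C=C(C)CC(C)=C1 | intermediate
9 | (3S)-3-(1,3,5-trimethylcyclohexa-2,5-dien-1-yl)butanenitrile | N#CC[C@H](C)C1(C)C=C(C)CC(C)=C1 | intermediate
10 | lithium salt of the α-cyano carbanion of 9 | [Li+].N#C[CH-][C@H](C)C1(C)C=C(C)CC(C)=C1 | intermediate
11 | (3S)-2-methyl-3-(1,3,5-trimethylcyclohexa-2,5-dien-1-yl)butanenitrile, both C2 epimers | N#CC(C)[C@H](C)C1(C)C=C(C)CC(C)=C1 | intermediate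
12 | (3S)-3-[2,3:5,6-diepoxy-1,3,5-trimethylcyclohexyl]-2-methylbutanenitrile, both oxirane oxygens cis to the C1 methyl and trans to the side chain, both C2 epimers | N#CC(C)[C@H](C)[C@@]1(C)[C@@H]2O[C@]2(C)C[C@]3(C)O[C@@H]31 | intermediate
13 | potassium (1R,2S,3R,5S,6S,7S,8S)-7-cyano-2,3-epoxy-1,3,5,7,8-pentamethylbicyclo[4.2.0]octan-5-olate | N#C[C@@]2(C)[C@H](C)[C@@]3(C)[C@@H]4O[C@]4(C)C[C@](C)([O-])[C@@H]23.[K+] | intermediate
14 | (1R,2S,3R,5S,6S,7S,8S)-2,3-epoxy-1,3,5,7,8-pentamethyl-5-(triethylsilyloxy)bicyclo[4.2.0]octane-7-carbonitrile | N#C[C@@]2(C)[C@H](C)[C@@]3(C)[C@@H]4O[C@]4(C)C[C@](C)(O[Si](CC)(CC)CC)[C@@H]23 | intermediate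
15 | (1R,5S,6R,7S,8R)-1,3,5,7,8-pentamethyl-5-(triethylsilyloxy)bicyclo[4.2.0]oct-2-ene-7-carbonitrile | N#C[C@@]2(C)[C@H](C)[C@@]3(C)C=C(C)C[C@](C)(O[Si](CC)(CC)CC)[C@@H]23 | intermediate
16 | (1R,5S,6R,7S,8R)-1,3,5,7,8-pentamethyl-5-(triethylsilyloxy)bicyclo[4.2.0]oct-2-ene-7-carbaldehyde | O=C[C@@]2(C)[C@H](C)[C@@]3(C)C=C(C)C[C@](C)(O[Si](CC)(CC)CC)[C@@H]23 | intermediate
17 | methyl 2-methyl-3-oxopentanoate | CCC(=O)C(C)C(=O)OC | starting material
18 | dilithium dianion of methyl 2-methyl-3-oxopentanoate (deprotonated at C2 and C4) | [Li+].[Li+].C[CH-]C(=O)[C-](C)C(=O)OC | intermediate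
19 | methyl 5-hydroxy-2,4-dimethyl-3-oxo-5-[(1R,5S,6R,7S,8R)-1,3,5,7,8-pentamethyl-5-(triethylsilyloxy)bicyclo[4.2.0]oct-2-en-7-yl]pentanoate, mixture at C2, C4 and C5 of the chain | COC(=O)C(C)C(=O)C(C)C(O)[C@@]2(C)[C@H](C)[C@@]3(C)C=C(C)C[C@](C)(O[Si](CC)(CC)CC)[C@@H]23 | intermediate
20 | methyl 2,4-dimethyl-3,5-dioxo-5-[(1R,5S,6R,7S,8R)-1,3,5,7,8-pentamethyl-5-(triethylsilyloxy)bicyclo[4.2.0]oct-2-en-7-yl]pentanoate | COC(=O)C(C)C(=O)C(C)C(=O)[C@@]2(C)[C@H](C)[C@@]3(C)C=C(C)C[C@](C)(O[Si](CC)(CC)CC)[C@@H]23 | intermediate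
21 | 4-hydroxy-3,5-dimethyl-6-[(1R,5S,6R,7S,8R)-1,3,5,7,8-pentamethyl-5-(triethylsilyloxy)bicyclo[4.2.0]oct-2-en-7-yl]-2H-pyran-2-one | Cc1c(O)c(C)c([C@@]2(C)[C@H](C)[C@@]3(C)C=C(C)C[C@](C)(O[Si](CC)(CC)CC)[C@@H]23)oc1=O | intermediate
22 | 2-methoxy-3,5-dimethyl-6-[(1R,5S,6R,7S,8R)-1,3,5,7,8-pentamethyl-5-(triethylsilyloxy)bicyclo[4.2.0]oct-2-en-7-yl]-4H-pyran-4-one | COc1oc([C@@]2(C)[C@H](C)[C@@]3(C)C=C(C)C[C@](C)(O[Si](CC)(CC)CC)[C@@H]23)c(C)c(=O)c1C | intermediate
23 | 6-[(1R,5S,6R,7S,8R)-5-hydroxy-1,3,5,7,8-pentamethylbicyclo[4.2.0]oct-2-en-7-yl]-2-methoxy-3,5-dimethyl-4H-pyran-4-one | COc1oc([C@@]2(C)[C@H](C)[C@@]3(C)C=C(C)C[C@](C)(O)[C@@H]23)c(C)c(=O)c1C | intermediate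
24 | 6-[(1R,2R,5S,6R,7S,8R)-2-hydroperoxy-5-hydroxy-1,3,5,7,8-pentamethylbicyclo[4.2.0]oct-3-en-7-yl]-2-methoxy-3,5-dimethyl-4H-pyran-4-one (hydroperoxide and hydroxyl both on the convex face) | COc1oc([C@@]2(C)[C@H](C)[C@@]3(C)[C@H](OO)C(C)=C[C@](C)(O)[C@@H]23)c(C)c(=O)c1C | intermediate
25 | 6-[(1R,2R,5S,6R,7S,8R)-2,5-epidioxy-1,3,5,7,8-pentamethylbicyclo[4.2.0]oct-3-en-7-yl]-2-methoxy-3,5-dimethyl-4H-pyran-4-one | COc1oc([C@@]2(C)[C@H](C)[C@@]3(C)[C@@H]4OO[C@@](C)(C=C4C)[C@@H]23)c(C)c(=O)c1C | target

Total step count: 17. Longest linear sequence: 17 steps (1 to 25).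

Steps most likely to fail

1. Step 17. The allyl cation may lose a proton or be captured from outside before the peroxide closes, or the acid may start Hock-type fragmentation of the allylic hydroperoxide. The fallback sets out from 23 and returns at 25. Anti elimination with SOCl2 and pyridine at −30 °C removes the C4 hydrogen trans to the hydroxyl and gives the conjugated bicyclo[4.2.0]octa-2,4-diene F1, which is kept below 0 °C to hold back electrocyclic ring opening. Tetraphenylporphyrin-sensitised photooxygenation at −40 °C then adds singlet oxygen in a [4+2] cycloaddition across C2 and C5 on the convex face and gives 25 directly. This replaces the cationic closure by a pericyclic one.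

2. Step 16. Hydrogen abstraction may take place at the C3 methyl group instead of C4, which would move the alkene out of the ring, or oxygen may be delivered to the concave face. The fallback sets out from 23 and returns at 25. The same anti elimination also gives, by loss of a methyl hydrogen, the exocyclic 5-methylidene 1,4-diene F2, which can be separated from F1 or carried on with it. In F2 the C4 hydrogens are doubly allylic, so the ene reaction of singlet oxygen should abstract there and give the conjugated dienyl hydroperoxide F3 (oxygen on C2, alkenes C3=C4 and C5=CH2, a transoid diene that cannot add a second oxygen molecule). PPTS in CH2Cl2–(CF3)2CHOH protonates the exocyclic methylene of F3 to the same C3–C5 allyl cation as in step 17, and the C2 hydroperoxide closes on C5 to give 25.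

3. Step 8 (with step 7). The carbanion may open the other diastereotopic oxirane, which would put the C8 methyl on the concave face, or an oxirane may sit on the wrong ring face and not cyclise. The fallback sets out from 11 and returns at 15. A Shi epoxidation (fructose-derived chiral ketone in the enantiomer matched to the C5=C6 alkene, Oxone, buffered MeCN–dimethoxymethane–water, 0 °C), stopped at one equivalent, epoxidises only that alkene on its face anti to the side chain and gives the monoepoxide F4. KHMDS in toluene then closes the cyclobutane on the only oxirane present to give the potassium alkoxide F5, and TESOTf silylates it in the flask to 15. The choice between the two alkenes is thus made by the reagent, and the deoxygenation of step 9 is no longer needed.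

Further compounds
F1 | step 17 | 2-methoxy-3,5-dimethyl-6-[(1R,6R,7S,8R)-1,3,5,7,8-pentamethylbicyclo[4.2.0]octa-2,4-dien-7-yl]-4H-pyran-4-one | COc1oc([C@@]2(C)[C@H](C)[C@@]3(C)C=C(C)C=C(C)[C@@H]23)c(C)c(=O)c1C
F2 | step 16 | 2-methoxy-3,5-dimethyl-6-[(1R,6R,7S,8R)-1,3,7,8-tetramethyl-5-methylidenebicyclo[4.2.0]oct-2-en-7-yl]-4H-pyran-4-one | COc1oc([C@@]2(C)[C@H](C)[C@@]3(C)C=C(C)CC(=C)[C@@H]23)c(C)c(=O)c1C
F3 | step 16 | 6-[(1R,2R,6R,7S,8R)-2-hydroperoxy-1,3,7,8-tetramethyl-5-methylidenebicyclo[4.2.0]oct-3-en-7-yl]-2-methoxy-3,5-dimethyl-4H-pyran-4-one | COc1oc([C@@]2(C)[C@H](C)[C@@]3(C)[C@H](OO)C(C)=CC(=C)[C@@H]23)c(C)c(=O)c1C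
F4 | step 8 | (3S)-3-[5,6-epoxy-1,3,5-trimethylcyclohex-2-en-1-yl]-2-methylbutanenitrile, oxirane cis to the C1 methyl, both C2 epimers | N#CC(C)[C@H](C)[C@@]1(C)C=C(C)C[C@]2(C)O[C@H]12
F5 | step 8 | potassium (1R,5S,6R,7S,8R)-7-cyano-1,3,5,7,8-pentamethylbicyclo[4.2.0]oct-2-en-5-olate | N#C[C@@]2(C)[C@H](C)[C@@]3(C)C=C(C)C[C@](C)([O-])[C@@H]23.[K+]
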